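The runs are simulated with constants of no real substance, noise included.

Monday's target stands at 31.7% at 8.00 min and Sunday's at 20.0%, and the two runs differ in second substrate, 0.36 M against 0.57 M. In the new flask, 0.260 M of reagent faces 0.520 M of substrates together, so the reagent is the limiting reagent and the substrates compete for it.

| setting | Monday's | Sunday's | flask |
|---|---|---|---|
| starting material | 0.26 M (in portions, 2) | 0.26 M (in portions, 2) | 0.26 M (in portions, 2) |
| reagent | 0.26 M | 0.26 M | 0.260 M |
| second substrate | 0.36 M | 0.57 M | 0.260 M |
| remark | run made earlier; portions every 8.0 s | run made earlier; portions every 8.0 s | the portions of starting material follow each other after 8.0 s, the first at the start |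
| time |  |  | 8.0 min |

| run | time / min | starting material / % | target / % |
|---|---|---|---|
| Monday's | 0.667 | 76.8 | 25.4 |
| Monday's | 2.00 | 71.3 | 27.8 |
| Monday's | 4.00 | 70.0 | 28.4 |
| Monday's | 6.00 | 70.0 | 30.2 |
| Monday's | 8.00 | 71.0 | 31.7 |
| Sunday's | 0.667 | 84.1 | 11.4 |
| Sunday's | 2.00 | 82.3 | 17.9 |
| Sunday's | 4.00 | 81.7 | 18.0 |
| Sunday's | 6.00 | 78.8 | 20.0 |
| Sunday's | 8.00 | 79.6 | 20.0 |

(readings scatter by 1 percentage point)

- what may be going on: second substrate + reagent <-> second product; starting material + reagent <-> target
- the reaction counts as stopped when no species that holds the starting material changes by six tenths of a point or more over the second half of the time

* which holds at 8.0 min: what has brought the reaction to rest, or that it has not come to rest (forward and back rates have come level / all of the starting material has reacted / it is still moving / the reagent has run out first)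
* how much of the starting material has reacted by 8.0 min
* how much target there is at 8.0 min, in percent of the starting material charged

On Monday, target forms at 0.0990 M/min on average over the first 0.667 min, but at 0.00215 M/min between 4.00 min and 8.00 min, a reading with its scatter. The later rate is therefore smaller by a factor of 46.0. Starting material, read at 71.0% of its charge at 8.00 min, is worth a factor of 1.41; we assign the remaining factor of 32.7 to falling free reagent and a rising back step. We read that accumulated slowing as forward and back rates coming close to level, so we reckon the end from a ratio and not from a time.

We write the reagent balance with free reagent set at nil, so that [second product] is the reagent charge less [target]. The last readings then give 0.459 on Monday and 0.437 on Sunday. We carry their mean, 0.448, as the exchange ratio, [target][second substrate]/([starting material][second product]). In the new flask the charges are equal, so in this balance, with free reagent at nil, [target] equals [second substrate] and [starting material] equals [second product]. Target over starting material is then the square root of the exchange ratio, 0.669, which gives 40.1% target.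

The forecast says forward and back rates have come level, with 40% reacted and 40% target, and of the ratios from the two runs it writes: “This agreement supports equilibrium control.”

    second substrate + reagent ⇌ second product (K = 93.0 /M, k = 0.670 /M/s)
    starting material + reagent ⇌ target (K = 44.0 /M, k = 0.320 /M/s)

At 8.00 min in the flask, forward and back rates have come level, with 38.1% reacted and 38.1% target. Free reagent there is 5.4% of its charge, not the nil of our balance, and our 40.1% lies 2 percentage points from the flask's target. Now take the neighbour charged with 0.16 M of starting material, which at 8.00 min holds 0.167 M of second product and 0.0929 M of second substrate. Our exchange ratio of 0.448 turns these into target over starting material of 0.806, or 44.6% target, and that neighbour holds 46.0%.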